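**Plan**

- Retrosynthesis cuts, in this order: (a) the ester C–O bond between C1 of the 3-hydroxy-3-methylglutarate unit and the allylic oxygen of Z-sinapyl alcohol; (b) the C3–C4 bond of the glutarate, with C4–C5 coming from an allyl group whose vinyl end is the latent C5 acid; (c) the Z C=C of the sinapyl unit, back to syringaldehyde.
- Enabling feature: C3 is a tertiary methyl carbinol between two methylenes (C2 and C4), which makes it the adduct of the ketone of an acetoacetate ester and an allyl nucleophile. The only ring is the arene, bought in syringaldehyde, so no ring is formed at any stage.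
- Forward: allylboronate 4 and benzyl acetoacetate 5 give carbinol 7. The vinyl group becomes the C5 acid and is masked as a 2-(trimethylsilyl)ethyl ester, and the benzyl ester is hydrogenolysed. Z-alcohol 17 is made from syringaldehyde, joined by Steglich esterification, and fluoride unmasks phenol and acid.
- Stereochemistry: C3 comes from catalyst-controlled allyl transfer (chiral 3,3'-dibromo-BINOL). It bears no hydrogen afterwards and is kept intact by never letting the two carboxyl arms become equivalent. The Z alkene comes from a kinetic Still–Gennari olefination.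

Key step: step 2

Assumption: by analogy with aryl methyl ketones, the CH2CO2Bn arm is taken to act as the large group; the diol enantiomer that leads to the R carbinol is assigned by the first run.

**Route**

Step 1
Reactants: 1 allylmagnesium bromide; 2 triisopropyl borate
Product: 4 allyldiisopropoxyborane, via magnesium ate complex 3 (not isolated)
Conditions: Et2O, −78 °C to rt; then HCl (1 equiv, in Et2O), 0 °C; filtration under argon, distillation
Reagents that add atoms: none
Why: Grignard borylation of a trialkyl borate: addition at −78 °C should stop at the tetracoordinate borate 3, which cannot take up a second allyl group, and one equivalent of anhydrous HCl then expels isopropanol to leave the neutral boronic ester.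

Step 2
Reactants: 5 benzyl acetoacetate; 4 allyldiisopropoxyborane (1.5 equiv)
Product: 7 benzyl (R)-3-hydroxy-3-methylhex-5-enoate, via borate ester 6 (not isolated)
Conditions: 3,3'-dibromo-1,1'-bi-2-naphthol (15 mol %, the enantiomer that gives the R carbinol), PhCF3/toluene 3:1, −35 °C; then aq. NaHCO3
Reagents that add atoms: none
Why: Proposed new method: the diol displaces one isopropoxide of 4 to give a more Lewis-acidic chiral allylboronate, the ketone oxygen of 5 binds boron and the allyl group migrates through a closed six-membered chair transition state (Zimmerman–Traxler-type allylboration) to give borate 6, from which isopropanol frees the diol and water frees the alcohol. The closest known reaction is the chiral-biphenol-catalysed allylboration of aryl and alkyl methyl ketones with this same boronate; a β-keto ester, with its enol content and second carbonyl, has not been established as the acceptor. No ring is closed; one skeletal bond (C3–C4) and one stereocentre (C3) are formed. C3 is set by the catalyst alone: the boron-bound diol blocks one quadrant, so the ketone should sit with the larger CH2CO2Bn arm pseudo-equatorial and methyl pseudo-axial in the chair, which, with the chosen diol enantiomer, presents the face leading to the R carbinol. The step needs site selectivity for the ketone over the ester carbonyl and the acidic C2 methylene; the ketone is the only carbonyl Lewis-basic and electrophilic enough to enter the chair, and the absence of base or any metal enolate former leaves C2 untouched. Sequestration of boron by the enol tautomer is countered by the excess of 4, the low temperature and the non-coordinating solvent.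

Step 3
Reactants: 7 benzyl (R)-3-hydroxy-3-methylhex-5-enoate
Product: 10 (R)-5-(benzyloxy)-3-hydroxy-3-methyl-5-oxopentanoic acid, via secondary ozonide 8 (not isolated), via aldehyde 9 (not isolated)
Conditions: O3, CH2Cl2, −78 °C (Sudan Red 7B end point); Me2S, −78 °C to rt; concentrate; NaClO2, NaH2PO4, 2-methylbut-2-ene, t-BuOH/H2O, 0 °C to rt
Reagents that add atoms: ozone, [O-][O+]=O; sodium chlorite, [Na+].[O-]Cl=O
Why: Ozonolysis (Criegee mechanism) should cleave the only alkene far faster than ozone attacks the benzyl arene, Me2S reduces ozonide 8 to aldehyde 9, which is used crude to avoid dehydration on silica, and the buffered Pinnick oxidation gives the acid without affecting the tertiary alcohol or C3, which has no hydrogen to lose.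

Step 4
Reactants: 10 (R)-5-(benzyloxy)-3-hydroxy-3-methyl-5-oxopentanoic acid
Product: 11 1-benzyl 5-[2-(trimethylsilyl)ethyl] (S)-3-hydroxy-3-methylpentanedioate
Conditions: Me3SiCH2CH2OH, DCC, DMAP (cat.), CH2Cl2, 0 °C to rt
Reagents that add atoms: 2-(trimethylsilyl)ethanol, C[Si](C)(C)CCO
Why: Steglich esterification: the O-acylisourea from the acid and DCC is passed by DMAP to the primary alcohol, while the hindered tertiary C3 hydroxyl does not compete and the benzyl ester is untouched, so the two carboxyl arms stay differentiated.

Step 5
Reactants: 11 1-benzyl 5-[2-(trimethylsilyl)ethyl] (S)-3-hydroxy-3-methylpentanedioate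
Product: 12 (S)-3-hydroxy-3-methyl-5-oxo-5-[2-(trimethylsilyl)ethoxy]pentanoic acid
Conditions: H2 (1 atm), 10% Pd/C, EtOAc, rt
Reagents that add atoms: none
Why: Catalytic hydrogenolysis of the benzylic C–O bond should free the C1 acid under neutral conditions, the silylethyl ester and the tertiary alcohol being inert and no alkene being present at this stage.

Step 6
Reactants: 13 syringaldehyde
Product: 14 4-[(tert-butyldimethylsilyl)oxy]-3,5-dimethoxybenzaldehyde
Conditions: TBSCl, imidazole, DMF, rt
Reagents that add atoms: tert-butyldimethylsilyl chloride, CC(C)(C)[Si](C)(C)Cl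
Why: Imidazole-promoted silylation of the phenol (Corey silyl ether protocol) masks the acidic, oxidation-prone phenol for the base and hydride steps that follow.

Step 7
Reactants: 14 4-[(tert-butyldimethylsilyl)oxy]-3,5-dimethoxybenzaldehyde; 15 methyl bis(2,2,2-trifluoroethyl)phosphonoacetate
Product: 16 methyl (Z)-3-{4-[(tert-butyldimethylsilyl)oxy]-3,5-dimethoxyphenyl}prop-2-enoate
Conditions: KN(SiMe3)2, 18-crown-6, THF, −78 °C
Reagents that add atoms: none
Why: Still–Gennari modification of the Horner–Wadsworth–Emmons olefination: with the electron-poor bis(trifluoroethyl) phosphonate and a dissociated potassium counter-ion the syn adduct eliminates faster than it reverts, so the kinetic Z enoate should predominate with this non-enolisable aryl aldehyde.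

Step 8
Reactants: 16 methyl (Z)-3-{4-[(tert-butyldimethylsilyl)oxy]-3,5-dimethoxyphenyl}prop-2-enoate
Product: 17 (Z)-3-{4-[(tert-butyldimethylsilyl)oxy]-3,5-dimethoxyphenyl}prop-2-en-1-ol
Conditions: i-Bu2AlH (2.5 equiv), CH2Cl2, −78 °C; aq. potassium sodium tartrate
Reagents that add atoms: none
Why: 1,2-Reduction of the enoate by i-Bu2AlH at −78 °C should give the allylic alcohol without conjugate reduction or loss of the Z geometry, and the aryl silyl ether tolerates the reagent.

Step 9
Reactants: 12 (S)-3-hydroxy-3-methyl-5-oxo-5-[2-(trimethylsilyl)ethoxy]pentanoic acid; 17 (Z)-3-{4-[(tert-butyldimethylsilyl)oxy]-3,5-dimethoxyphenyl}prop-2-en-1-ol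
Product: 18 1-[(Z)-3-{4-[(tert-butyldimethylsilyl)oxy]-3,5-dimethoxyphenyl}prop-2-en-1-yl] 5-[2-(trimethylsilyl)ethyl] (S)-3-hydroxy-3-methylpentanedioate
Conditions: DCC, DMAP (cat.), CH2Cl2, 0 °C to rt, exclusion of light
Reagents that add atoms: none
Why: Steglich esterification activates the carboxyl group and not the allylic C–O bond, so no allyl cation or allylic transposition can scramble the Z alkene, and the tertiary hydroxyl, the silylethyl ester and the aryl silyl ether are spectators.

Step 10
Reactants: 18 the doubly silyl-protected diester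
Product: 19 (3R)-3-hydroxy-5-{[(2Z)-3-(4-hydroxy-3,5-dimethoxyphenyl)prop-2-en-1-yl]oxy}-3-methyl-5-oxopentanoic acid (CNP0150281.1)
Conditions: tris(dimethylamino)sulfonium difluorotrimethylsilicate (TASF, 3 equiv), DMF, 0 °C to rt; then AcOH, pH 4 buffer
Reagents that add atoms: none
Why: Fluoride-induced desilylation should remove both silicon groups in one operation, the aryl silyl ether by attack at silicon and the 2-(trimethylsilyl)ethyl ester by β-fragmentation with loss of ethene, under conditions mild enough for the allylic ester, the Z alkene and the tertiary alcohol, and the acetic acid quench returns the phenol and the acid.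

**Compound list**

1 | allylmagnesium bromide | C=CC[Mg]Br | starting material
2 | triisopropyl borate | CC(C)OB(OC(C)C)OC(C)C | starting material
3 | bromomagnesium allyltriisopropoxyborate (not isolated) | C=CC[B-](OC(C)C)(OC(C)C)OC(C)C.[Mg+]Br | intermediate
4 | allyldiisopropoxyborane | C=CCB(OC(C)C)OC(C)C | intermediate
5 | benzyl acetoacetate | CC(=O)CC(=O)OCc1ccccc1 | starting material
6 | benzyl (R)-3-[(diisopropoxyboranyl)oxy]-3-methylhex-5-enoate (not isolated) | O=C(OCc1ccccc1)C[C@](C)(OB(OC(C)C)OC(C)C)CC=C | intermediate
7 | benzyl (R)-3-hydroxy-3-methylhex-5-enoate | O=C(OCc1ccccc1)C[C@](C)(O)CC=C | intermediate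
8 | benzyl (3R)-3-hydroxy-3-methyl-4-(1,2,4-trioxolan-3-yl)butanoate, mixture at the ring carbon (not isolated) | O=C(OCc1ccccc1)C[C@](C)(O)CC1OCOO1 | intermediate
9 | benzyl (R)-3-hydroxy-3-methyl-5-oxopentanoate (not isolated) | O=C(OCc1ccccc1)C[C@](C)(O)CC=O | intermediate
10 | (R)-5-(benzyloxy)-3-hydroxy-3-methyl-5-oxopentanoic acid | O=C(OCc1ccccc1)C[C@](C)(O)CC(=O)O | intermediate
11 | 1-benzyl 5-[2-(trimethylsilyl)ethyl] (S)-3-hydroxy-3-methylpentanedioate | O=C(OCc1ccccc1)C[C@](C)(O)CC(=O)OCC[Si](C)(C)C | intermediate
12 | (S)-3-hydroxy-3-methyl-5-oxo-5-[2-(trimethylsilyl)ethoxy]pentanoic acid | OC(=O)C[C@](C)(O)CC(=O)OCC[Si](C)(C)C | intermediate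
13 | syringaldehyde | COc1cc(C=O)cc(OC)c1O | starting material
14 | 4-[(tert-butyldimethylsilyl)oxy]-3,5-dimethoxybenzaldehyde | COc1cc(C=O)cc(OC)c1O[Si](C)(C)C(C)(C)C | intermediate
15 | methyl bis(2,2,2-trifluoroethyl)phosphonoacetate | COC(=O)CP(=O)(OCC(F)(F)F)OCC(F)(F)F | starting material
16 | methyl (Z)-3-{4-[(tert-butyldimethylsilyl)oxy]-3,5-dimethoxyphenyl}prop-2-enoate | COC(=O)/C=C\c1cc(OC)c(O[Si](C)(C)C(C)(C)C)c(OC)c1 | intermediate
17 | (Z)-3-{4-[(tert-butyldimethylsilyl)oxy]-3,5-dimethoxyphenyl}prop-2-en-1-ol | OC/C=C\c1cc(OC)c(O[Si](C)(C)C(C)(C)C)c(OC)c1 | intermediate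
18 | 1-[(Z)-3-{4-[(tert-butyldimethylsilyl)oxy]-3,5-dimethoxyphenyl}prop-2-en-1-yl] 5-[2-(trimethylsilyl)ethyl] (S)-3-hydroxy-3-methylpentanedioate | COc1cc(/C=C\COC(=O)C[C@](C)(O)CC(=O)OCC[Si](C)(C)C)cc(OC)c1O[Si](C)(C)C(C)(C)C | intermediate
19 | (3R)-3-hydroxy-5-{[(2Z)-3-(4-hydroxy-3,5-dimethoxyphenyl)prop-2-en-1-yl]oxy}-3-methyl-5-oxopentanoic acid | COc1cc(/C=C\COC(=O)C[C@](C)(O)CC(=O)O)cc(OC)c1O | target

**Step count**

Total: 10 steps. Longest linear sequence: 7 steps (steps 1, 2, 3, 4, 5, 9, 10); the alcohol branch (steps 6, 7, 8) joins at step 9.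

**Steps most likely to fail**

Step 2. The enol tautomer of the β-keto ester may tie up the boron reagent as a chelate and stall turnover, or the catalyst may discriminate poorly between methyl and CH2CO2Bn. The fallback uses known chemistry and sets out from 5. Barbier allylation with allyl bromide and Zn dust in THF/saturated aqueous NH4Cl, which is established for β-keto esters and forms no enolate, would give racemic benzyl 3-hydroxy-3-methylhex-5-enoate F1. Its enantiomers would be separated by preparative chromatography on a polysaccharide chiral stationary phase; the S enantiomer is set aside and the R enantiomer is 7, where the route is rejoined.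

Step 10. Basic fluoride liberates a phenoxide in conjugation with the allylic ester, which may expel the carboxylate through an extended quinone methide, cleave the ester or erode the Z geometry. The fallback sets out from 13 and masks the phenol with a fluoride-stable, acid-labile acetal.
- Ethyl vinyl ether and pyridinium p-toluenesulfonate in CH2Cl2 would give 4-(1-ethoxyethoxy)-3,5-dimethoxybenzaldehyde F2, racemic at the acetal carbon, which is of no consequence.
- The olefination of step 7 with 15 would give methyl (Z)-3-[4-(1-ethoxyethoxy)-3,5-dimethoxyphenyl]prop-2-enoate F3, and i-Bu2AlH reduction the Z allylic alcohol F4.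
- DCC/DMAP coupling with 12 would give the acetal-protected silylethyl diester F5.
- Bu4NF in THF would then cleave only the silylethyl ester, with no phenoxide formed, to give the acetal-protected acid F6.
- AcOH/THF/H2O at rt would remove the acetal and arrive at 19.

Step 7. The olefination may give insufficient Z selectivity with this electron-rich aldehyde, or the geometry may drift during reduction and handling. The fallback sets out from 14 and fixes the geometry by alkyne semi-hydrogenation. CBr4/PPh3 in CH2Cl2 (Corey–Fuchs) would give tert-butyl[4-(2,2-dibromoethenyl)-2,6-dimethoxyphenoxy]dimethylsilane F7. n-BuLi (2 equiv) in THF at −78 °C followed by paraformaldehyde would give 3-{4-[(tert-butyldimethylsilyl)oxy]-3,5-dimethoxyphenyl}prop-2-yn-1-ol F8. Hydrogenation over Pd/CaCO3 poisoned with Pb(OAc)2 and quinoline in EtOAc would deliver 17, where the route is rejoined.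

**Further compounds**

F1 | step 2 | racemic benzyl 3-hydroxy-3-methylhex-5-enoate | O=C(OCc1ccccc1)CC(C)(O)CC=C
F2 | step 10 | 4-(1-ethoxyethoxy)-3,5-dimethoxybenzaldehyde | CCOC(C)Oc1c(OC)cc(C=O)cc1OC
F3 | step 10 | methyl (Z)-3-[4-(1-ethoxyethoxy)-3,5-dimethoxyphenyl]prop-2-enoate | COC(=O)/C=C\c1cc(OC)c(OC(C)OCC)c(OC)c1
F4 | step 10 | (Z)-3-[4-(1-ethoxyethoxy)-3,5-dimethoxyphenyl]prop-2-en-1-ol | OC/C=C\c1cc(OC)c(OC(C)OCC)c(OC)c1
F5 | step 10 | 1-{(Z)-3-[4-(1-ethoxyethoxy)-3,5-dimethoxyphenyl]prop-2-en-1-yl} 5-[2-(trimethylsilyl)ethyl] (S)-3-hydroxy-3-methylpentanedioate | COc1cc(/C=C\COC(=O)C[C@](C)(O)CC(=O)OCC[Si](C)(C)C)cc(OC)c1OC(C)OCC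
F6 | step 10 | (3R)-5-{[(2Z)-3-[4-(1-ethoxyethoxy)-3,5-dimethoxyphenyl]prop-2-en-1-yl]oxy}-3-hydroxy-3-methyl-5-oxopentanoic acid | COc1cc(/C=C\COC(=O)C[C@](C)(O)CC(=O)O)cc(OC)c1OC(C)OCC
F7 | step 7 | tert-butyl[4-(2,2-dibromoethenyl)-2,6-dimethoxyphenoxy]dimethylsilane | COc1cc(C=C(Br)Br)cc(OC)c1O[Si](C)(C)C(C)(C)C
F8 | step 7 | 3-{4-[(tert-butyldimethylsilyl)oxy]-3,5-dimethoxyphenyl}prop-2-yn-1-ol | OCC#Cc1cc(OC)c(O[Si](C)(C)C(C)(C)C)c(OC)c1
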